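**Plan**

1. Numbering: C1 is the lactone-fused CH that carries C15 (lactone α-carbon with the exocyclic CH2, C17); C2 is the ring CH2, C3 the acetoxy CH, C4 the methyl carbinol, C7=C8 and C11=C12 the E-olefins, C13 the second acetoxy CH, C14 the lactone O–CH, C16 the carbonyl. Enabling feature: C1 is the β-carbon of the α-methylene-γ-lactone ring (O–C14–C1–C15–C16) and C2 is a CH2 flanked by the C3 oxygen. C1–C2 is therefore the bond a C2 radical makes when it adds to a butenolide whose α-CH2SO2Ph group then leaves to unveil C15=C17; a C2 anion would instead expel the C3 oxygen.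
2. Retrosynthetic cuts, in order: the two acetates and the protecting groups; C1–C2 (radical SH2′ closure of the 14-membered ring); C13–C14 (vinylogous aldol). This leaves a farnesol-derived C2–C13 iodo enal and a 3-(phenylsulfonylmethyl)butenolide made from α-methylene-γ-butyrolactone and sodium benzenesulfinate.
3. Forward: farnesol is functionalised at both ends (C2 iodide, C3/C4 acetonide, C13 enal). C7=C8 is then masked as its oxirane, because the C2 radical is a hept-6-enyl radical towards that olefin and would close a six-membered ring, or take an allylic hydrogen from C6, faster than a macrocycle can form. The preformed butenolide ring is attached by the aldol; the 14-membered ring arises last, in the step that also turns the butenolide into the α-methylene lactone. Deoxygenation, deprotection and acetylation finish the route.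
4. Stereochemistry: C3 and C4 come from Sharpless epoxidation (L-(+)-tartrate) and inverting hydrolysis at C4. C13 and C14 come from the catalyst of an anti-selective vinylogous Mukaiyama aldol. C1 comes from ring closure on the butenolide face opposite the C14–C13 bond (trans lactone). Both E-olefins come from farnesol, C7=C8 being returned by a stereospecific deoxygenation.

Key step: step 13

Remark on the chemistry: the peracid of step 7 is not expected to tell the two faces of C7=C8 apart, so every compound from the epoxy enal to the macrocycle is carried as both trans-7,8-oxiranes (7S,8S drawn, 7R,8R alongside), which converge when the olefin is restored in step 14.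

Catalyst of step 11: the pseudoenantiomer that leads to the (13S,14R) series is chosen by trial of the quinine- and quinidine-derived salts, with nothing else changed.

**Route**

Step 1
Reactants: 1 (2E,6E)-farnesol
Product: 2 (2S,3S)-2,3-epoxyfarnesol
Conditions: Ti(OiPr)4 (10 mol %), L-(+)-diethyl tartrate (12 mol %), tBuOOH, 4 Å MS, CH2Cl2, −20 °C
Reagents that add atoms: tert-butyl hydroperoxide, CC(C)(C)OO
Why: Sharpless asymmetric epoxidation of the allylic alcohol; the titanium tartrate complex delivers oxygen only to the hydroxyl-bearing olefin and, with the L-(+)-tartrate, to the face that gives the (2S,3S)-epoxide, which fixes C3 and provisionally C4 of the target.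

Step 2
Reactants: 2 (2S,3S)-2,3-epoxyfarnesol
Product: 3 (2S,3R,6E)-3,7,11-trimethyldodeca-6,10-diene-1,2,3-triol
Conditions: HClO4 (cat.), THF/H2O 3:1, 0 °C to rt
Reagents that add atoms: water, O
Why: Acid-catalysed epoxide hydrolysis of borderline SN2 type, in which water attacks the tertiary oxirane carbon anti to the leaving oxygen, so that the future C4 is inverted (3S to 3R in chain numbering) while the future C3 keeps its C–O bond, giving the erythro diol of the target.

Step 3
Reactants: 3 (2S,3R,6E)-3,7,11-trimethyldodeca-6,10-diene-1,2,3-triol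
Product: 4 (2R,3R,6E)-1-iodo-3,7,11-trimethyldodeca-6,10-diene-2,3-diol
Conditions: PPh3, I2, imidazole (reagent pre-formed), THF/MeCN, 0 °C
Reagents that add atoms: iodine, I-I
Why: Appel-type iodination that takes place at the unhindered primary hydroxyl and leaves the secondary and tertiary carbinols, and both stereocenters, untouched (the descriptor at the secondary carbon changes only because iodine alters the priorities).

Step 4
Reactants: 4 (2R,3R,6E)-1-iodo-3,7,11-trimethyldodeca-6,10-diene-2,3-diol
Product: 5 (4R,5R)-4-(iodomethyl)-2,2,5-trimethyl-5-[(3E)-4,8-dimethylnona-3,7-dien-1-yl]-1,3-dioxolane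
Conditions: Me2C(OMe)2, PPTS (cat.), CH2Cl2, rt
Reagents that add atoms: 2,2-dimethoxypropane, COC(C)(C)OC
Why: Acid-catalysed transketalisation closes the dioxolane on the secondary/tertiary 1,2-diol; no stereocenter changes.

Step 5
Reactants: 5 iodo acetonide
Product: 6 (2E,6E)-9-[(4R,5R)-5-(iodomethyl)-2,2,4-trimethyl-1,3-dioxolan-4-yl]-2,6-dimethylnona-2,6-dien-1-ol
Conditions: SeO2 (cat.), tBuOOH, salicylic acid (cat.), CH2Cl2, 0 °C to rt
Reagents that add atoms: tert-butyl hydroperoxide, CC(C)(C)OO
Why: SeO2 allylic oxidation (ene reaction, then 2,3-sigmatropic shift) kept turning over by tBuOOH, which attacks the most electron-rich, terminal trisubstituted olefin at its E-methyl group and gives the E-allylic alcohol at the future C13.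

Step 6
Reactants: 6 allylic alcohol
Product: 7 (2E,6E)-9-[(4R,5R)-5-(iodomethyl)-2,2,4-trimethyl-1,3-dioxolan-4-yl]-2,6-dimethylnona-2,6-dienal
Conditions: MnO2, CH2Cl2, rt
Reagents that add atoms: none
Why: MnO2 oxidation, selective for allylic alcohols, gives the E-enal without touching iodide, acetal or the isolated olefin.

Step 7
Reactants: 7 dienal
Product: 8 (2E)-5-[(2S,3S)-3-{2-[(4R,5R)-5-(iodomethyl)-2,2,4-trimethyl-1,3-dioxolan-4-yl]ethyl}-2-methyloxiran-2-yl]-2-methylpent-2-enal (7,8-epoxy enal)
Conditions: mCPBA (1.05 equiv), NaHCO3, CH2Cl2, −20 °C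
Reagents that add atoms: 3-chloroperoxybenzoic acid, O=C(OO)c1cccc(Cl)c1
Why: Prilezhaev epoxidation in which the peracid takes the electron-rich isolated C7=C8 in preference to the electron-poor enal olefin, syn addition giving the trans-oxirane on either face, while one equivalent at low temperature is expected to leave the hindered, β-oxygenated primary iodide unoxidised; the oxirane masks the only olefin the later C2 radical could reach by 6-exo closure.

Step 8
Reactants: 9 α-methylene-γ-butyrolactone; 10 sodium benzenesulfinate
Product: 11 rac-3-iodo-3-[(phenylsulfonyl)methyl]dihydrofuran-2(3H)-one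
Conditions: I2, EtOAc/H2O, rt, ambient light
Reagents that add atoms: iodine, I-I
Why: Radical iodosulfonylation (atom-transfer addition of PhSO2I formed from the sulfinate and I2): the sulfonyl radical adds to the exocyclic CH2 and the tertiary α-lactone radical takes up iodine; the new quaternary center is racemic and is destroyed in step 9.

Step 9
Reactants: 11 iodo sulfone
Product: 13 3-[(phenylsulfonyl)methyl]furan-2(5H)-one, via exocyclic vinyl sulfone 12 (not isolated)
Conditions: Et3N (3 equiv), EtOAc, rt to 60 °C
Reagents that add atoms: none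
Why: Dehydroiodination (E2, through the acidic hydrogens next to sulfur) followed by amine-mediated 1,3-prototropic shift of the vinyl sulfone into the more stable endocyclic allyl sulfone, the course known for methacrylate-derived iodosulfones.

Step 10
Reactants: 13 3-[(phenylsulfonyl)methyl]furan-2(5H)-one
Product: 14 3-[(phenylsulfonyl)methyl]-2-(trimethylsilyloxy)furan
Conditions: TMSOTf, Et3N, CH2Cl2, −78 to 0 °C; pentane, filtration under Ar; used crude
Reagents that add atoms: trimethylsilyl trifluoromethanesulfonate, C[Si](C)(C)OS(=O)(=O)C(F)(F)F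
Why: Soft enolisation: silylation of the lactone carbonyl and γ-deprotonation by Et3N give the aromatic 2-silyloxyfuran without a free dienolate that could expel sulfinate.

Step 11
Reactants: 8 7,8-epoxy enal; 14 silyloxyfuran
Product: 16 (13S,14R)-hydroxy butenolide (anti aldol adduct), via trimethylsilyl ether 15 (not isolated)
Conditions: 1-[3,5-bis(trifluoromethyl)phenyl]-3-(9-deoxy-9-epi-quinin-9-yl or 9-deoxy-9-epi-quinidin-9-yl)thiourea·CF3CO2H (10 mol %, whichever gives 13S,14R), CH2Cl2/Et2O, −20 °C; then aq. citric acid, THF, 0 °C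
Reagents that add atoms: none
Why: Catalytic asymmetric vinylogous Mukaiyama aldol addition: the thiourea/ammonium unit of the cinchona salt binds the enal by hydrogen bonds, the carboxylate assists silyl transfer, and the furan attacks through C5 (C3 being blocked) in an open, anti-selective arrangement, so that the catalyst sets both C14 and C13 as the (13S,14R) pair.

Step 12
Reactants: 16 (13S,14R)-hydroxy butenolide
Product: 17 C13 triethylsilyl ether (radical precursor)
Conditions: Et3SiCl, imidazole, CH2Cl2, 0 °C
Reagents that add atoms: chlorotriethylsilane, CC[Si](Cl)(CC)CC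
Why: Silyl ether formation under mild base that should neither epimerise C14 nor provoke loss of sulfinate; no stereocenter changes.

Step 13
Reactants: 17 C13 triethylsilyl ether (C2 iodide, C3/C4 acetonide, 7,8-oxirane, 3-(phenylsulfonylmethyl)butenolide at C14)
Product: 18 (1R,3S,4R,7S,8S,13S,14R)-7,8-epoxy-3,4-(isopropylidenedioxy)-13-(triethylsilyloxy)cembra-11E,15(17)-dien-16,14-olide
Conditions: Bu3SnSnBu3 (1.2 equiv), hν (sunlamp, Pyrex), degassed benzene (1 mM), 15–20 °C
Reagents that add atoms: none
Why: Proposed new method: Light cleaves the ditin to Bu3Sn radicals, which abstract iodine from C2; the primary C2 radical adds to C1, the β-carbon of the butenolide, and the C15 α-acyl radical thus formed expels PhSO2 radical, which attacks the ditin and returns Bu3Sn radical, so that no hydrogen donor is present to reduce the radical before it cyclises. The closest known reactions are ditin-mediated SH2′ allylations of alkyl iodides with 2-(arylsulfonylmethyl)acrylates and tin-hydride macrocyclisations of ω-iodoalkyl enones and enoates to 14-membered rings. The carbocycle closes in the 14-exo-trig mode, since the radical bonds to C1 and C15 stays outside the new ring. The C1 center is set under substrate control: the tether leaves C14 on one face of the planar butenolide, and bond formation on the opposite face avoids eclipsing the new C1–C2 bond with C14–C13 and the silyloxy and methyl groups at C13 and C12, which should give the trans-fused (1R) lactone, in line with intermolecular radical additions to 5-substituted butenolides. The step needs attack at C1 and not at C15 (only C1 attack gives the acyl-stabilised radical that can fragment), ring closure ahead of other intramolecular paths (C7=C8, which as an olefin would capture the C2 radical by 6-exo closure or give up an allylic hydrogen from C6, is present as the oxirane) and ahead of addition to the methylene lactone of product already formed (hence the 1 mM dilution).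

Step 14
Reactants: 18 epoxy macrocycle
Product: 19 (1R,3S,4R,13S,14R)-3,4-(isopropylidenedioxy)-13-(triethylsilyloxy)cembra-7E,11E,15(17)-trien-16,14-olide
Conditions: Ph3P=Se, CF3CO2H, CH2Cl2, 0 °C to rt
Reagents that add atoms: none
Why: Stereospecific epoxide deoxygenation with triphenylphosphine selenide and acid: selenium opens the protonated oxirane with inversion, oxygen passes to phosphorus with a second inversion and selenium is extruded, so both oxirane diastereomers return the E-olefin C7=C8 (partial loss of the silyl ether here would not matter, since step 15 removes it).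

Step 15
Reactants: 19 triene acetonide silyl ether
Product: 20 (1R,3S,4R,13S,14R)-3,4,13-trihydroxycembra-7E,11E,15(17)-trien-16,14-olide
Conditions: 1 M aq. HCl, THF, rt
Reagents that add atoms: none
Why: Acid-catalysed hydrolysis of the isopropylidene acetal and of the silyl ether sets free the C3, C4 and C13 hydroxyls; no stereocenter is touched.

Step 16
Reactants: 20 triol
Product: 21 crassocolide B
Conditions: Ac2O, pyridine, DMAP (cat.), CH2Cl2, 0 °C to rt
Reagents that add atoms: acetic anhydride, CC(=O)OC(C)=O
Why: Acylation esterifies the two secondary hydroxyls at C3 and C13, while the tertiary C4 carbinol does not react under these conditions.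

**Compound list**

1 | (2E,6E)-farnesol, (2E,6E)-3,7,11-trimethyldodeca-2,6,10-trien-1-ol | CC(C)=CCC/C(C)=C/CC/C(C)=C/CO | starting material
2 | (2S,3S)-2,3-epoxyfarnesol, [(2S,3S)-3-[(3E)-4,8-dimethylnona-3,7-dien-1-yl]-3-methyloxiran-2-yl]methanol | OC[C@@H]1O[C@@]1(C)CC/C=C(\C)CCC=C(C)C | intermediate
3 | (2S,3R,6E)-3,7,11-trimethyldodeca-6,10-diene-1,2,3-triol | OC[C@H](O)[C@](C)(O)CC/C=C(\C)CCC=C(C)C | intermediate
4 | (2R,3R,6E)-1-iodo-3,7,11-trimethyldodeca-6,10-diene-2,3-diol | IC[C@H](O)[C@](C)(O)CC/C=C(\C)CCC=C(C)C | intermediate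
5 | (4R,5R)-4-(iodomethyl)-2,2,5-trimethyl-5-[(3E)-4,8-dimethylnona-3,7-dien-1-yl]-1,3-dioxolane | IC[C@@H]1OC(C)(C)O[C@]1(C)CC/C=C(\C)CCC=C(C)C | intermediate
6 | (2E,6E)-9-[(4R,5R)-5-(iodomethyl)-2,2,4-trimethyl-1,3-dioxolan-4-yl]-2,6-dimethylnona-2,6-dien-1-ol | IC[C@@H]1OC(C)(C)O[C@]1(C)CC/C=C(\C)CC/C=C(\C)CO | intermediate
7 | (2E,6E)-9-[(4R,5R)-5-(iodomethyl)-2,2,4-trimethyl-1,3-dioxolan-4-yl]-2,6-dimethylnona-2,6-dienal | IC[C@@H]1OC(C)(C)O[C@]1(C)CC/C=C(\C)CC/C=C(\C)C=O | intermediate
8 | (2E)-5-[(2S,3S)-3-{2-[(4R,5R)-5-(iodomethyl)-2,2,4-trimethyl-1,3-dioxolan-4-yl]ethyl}-2-methyloxiran-2-yl]-2-methylpent-2-enal (7S,8S-oxirane drawn; 7R,8R epimer alongside) | IC[C@@H]1OC(C)(C)O[C@]1(C)CC[C@@H]2O[C@@]2(C)CC/C=C(\C)C=O | intermediate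
9 | α-methylene-γ-butyrolactone, 3-methylidenedihydrofuran-2(3H)-one | C=C1CCOC1=O | starting material
10 | sodium benzenesulfinate | [Na+].[O-]S(=O)c1ccccc1 | starting material
11 | rac-3-iodo-3-[(phenylsulfonyl)methyl]dihydrofuran-2(3H)-one | O=C1OCCC1(I)CS(=O)(=O)c1ccccc1 | intermediate
12 | (E)-3-[(phenylsulfonyl)methylidene]dihydrofuran-2(3H)-one | O=C1OCC/C1=C\S(=O)(=O)c1ccccc1 | intermediate
13 | 3-[(phenylsulfonyl)methyl]furan-2(5H)-one | O=C1OCC=C1CS(=O)(=O)c1ccccc1 | intermediate
14 | 3-[(phenylsulfonyl)methyl]-2-(trimethylsilyloxy)furan | C[Si](C)(C)Oc1occc1CS(=O)(=O)c1ccccc1 | intermediate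
15 | C13 trimethylsilyl ether of 16 (13S,14R; 7S,8S-oxirane drawn) | IC[C@@H]1OC(C)(C)O[C@]1(C)CC[C@@H]2O[C@@]2(C)CC/C=C(\C)[C@H](O[Si](C)(C)C)[C@@H]3OC(=O)C(CS(=O)(=O)c4ccccc4)=C3 | intermediate
16 | (5R)-5-[(1S,2E)-1-hydroxy-2-methylpent-2-en-1-yl]-3-[(phenylsulfonyl)methyl]furan-2(5H)-one whose pentenyl C5 carries the 2-methyl-3-[2-(iodomethyl-dioxolanyl)ethyl]oxirane of 8; anti aldol adduct (3R,4R,13S,14R in ring numbering; 7S,8S-oxirane drawn) | IC[C@@H]1OC(C)(C)O[C@]1(C)CC[C@@H]2O[C@@]2(C)CC/C=C(\C)[C@H](O)[C@@H]3OC(=O)C(CS(=O)(=O)c4ccccc4)=C3 | intermediate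
17 | C13 triethylsilyl ether of 16, radical precursor (3R,4R,13S,14R; 7S,8S-oxirane drawn) | IC[C@@H]1OC(C)(C)O[C@]1(C)CC[C@@H]2O[C@@]2(C)CC/C=C(\C)[C@H](O[Si](CC)(CC)CC)[C@@H]3OC(=O)C(CS(=O)(=O)c4ccccc4)=C3 | intermediate
18 | (1R,3S,4R,7S,8S,13S,14R)-7,8-epoxy-3,4-(isopropylidenedioxy)-13-(triethylsilyloxy)cembra-11E,15(17)-dien-16,14-olide (7R,8R epimer alongside) | C=C1C(=O)O[C@@H]2[C@@H]1C[C@@H]3OC(C)(C)O[C@]3(C)CC[C@@H]4O[C@@]4(C)CC/C=C(\C)[C@@H]2O[Si](CC)(CC)CC | intermediate
19 | (1R,3S,4R,13S,14R)-3,4-(isopropylidenedioxy)-13-(triethylsilyloxy)cembra-7E,11E,15(17)-trien-16,14-olide | C=C1C(=O)O[C@@H]2[C@@H]1C[C@@H]3OC(C)(C)O[C@]3(C)CC/C=C(\C)CC/C=C(\C)[C@@H]2O[Si](CC)(CC)CC | intermediate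
20 | (1R,3S,4R,13S,14R)-3,4,13-trihydroxycembra-7E,11E,15(17)-trien-16,14-olide | C=C1C(=O)O[C@@H]2[C@@H]1C[C@H](O)[C@](C)(O)CC/C=C(\C)CC/C=C(\C)[C@@H]2O | intermediate
21 | crassocolide B, (1R,3S,4R,13S,14R)-3,13-diacetoxy-4-hydroxycembra-7E,11E,15(17)-trien-16,14-olide | C=C1C(=O)O[C@@H]2[C@@H]1C[C@H](OC(C)=O)[C@](C)(O)CC/C=C(\C)CC/C=C(\C)[C@@H]2OC(C)=O | target

**Step count and risks**

Total steps: 16. Longest linear sequence: 13 steps (steps 1–7 and 11–16, from farnesol); steps 8–10 form the side branch that joins in step 11.

Steps most likely to fail: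

1. Step 13 (new method). Ring closure onto the β-substituted butenolide carbon may be slow. The C2 radical may then add to the methylene lactone of product already formed (oligomers), be lost by chain termination, or bond to the wrong face of C1; stannyl radicals may also displace the sulfonyl group directly. The fallback uses known chemistry, sets out from 8 and comes back to the route at 18. The cinchona-salt-catalysed vinylogous aldol of step 11 is run on 8 with commercial 2-(trimethylsilyloxy)furan and gives, through the sulfone-free silyl ether F1, the sulfone-free anti alcohol F2, which Et3SiCl and imidazole convert into the sulfone-free triethylsilyl ether F3. Slow addition of Bu3SnH and AIBN to F3 in refluxing benzene at high dilution closes the 14-membered ring by reductive (Giese-type) addition of the C2 radical to C1, a known class of radical macrocyclisation onto α,β-unsaturated carbonyl acceptors, and gives the saturated trans-lactone F4, which is no radical acceptor. α-Methylenation follows: LDA and dimethyl(methylidene)ammonium iodide give the Mannich base F5, MeI gives the ammonium iodide F6, and NaHCO3 eliminates trimethylamine to give 18.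

2. Step 11. With the new 3-substituted donor and an α-branched enal the anti/syn ratio may erode, and any free dienolate can lose sulfinate. The fallback corrects the configuration at C13 after the addition instead of relying on the catalyst for it; it sets out from 8 and 14 and comes back to the route at 16. The addition is run as in step 11, and the C13 epimer, which arises through its trimethylsilyl ether F7 and is isolated as the syn alcohol F8 (13R,14R), is kept. A Mitsunobu reaction (PPh3 and DIAD premixed, HCO2H, THF, 0 °C) inverts C13 and gives the formate F9 (13S), and KHCO3 in MeOH removes the formyl group to give 16.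

3. Step 14. Acid may open or rearrange the protonated oxirane (transannular participation of C11=C12 or of the acetal oxygens) faster than selenium is transferred, and the protecting groups may be lost unevenly. The fallback sets out from 18 and comes back to the route at 19. It replaces the acid-triggered chalcogen exchange by neutral oxygen abstraction with a rhodium carbenoid: Rh2(OAc)4 (cat.) and dimethyl diazomalonate in benzene at reflux form an oxonium ylide at the oxirane oxygen, which loses dimethyl oxomalonate and returns the E-olefin with retention of geometry. No new compound lies on this path.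

**Further compounds**

F1 | step 13 | C13 trimethylsilyl ether of F2 (7S,8S-oxirane drawn) | IC[C@@H]1OC(C)(C)O[C@]1(C)CC[C@@H]2O[C@@]2(C)CC/C=C(\C)[C@H](O[Si](C)(C)C)[C@@H]3OC(=O)C=C3
F2 | step 13 | (13S,14R) anti aldol adduct of 8 with furan-2(5H)-one, the analogue of 16 without the sulfonylmethyl group | IC[C@@H]1OC(C)(C)O[C@]1(C)CC[C@@H]2O[C@@]2(C)CC/C=C(\C)[C@H](O)[C@@H]3OC(=O)C=C3
F3 | step 13 | C13 triethylsilyl ether of F2 | IC[C@@H]1OC(C)(C)O[C@]1(C)CC[C@@H]2O[C@@]2(C)CC/C=C(\C)[C@H](O[Si](CC)(CC)CC)[C@@H]3OC(=O)C=C3
F4 | step 13 | (1R,3S,4R,7S,8S,13S,14R)-7,8-epoxy-3,4-(isopropylidenedioxy)-13-(triethylsilyloxy)cembr-11E-en-16,14-olide carrying CH2 at C15 (saturated trans-lactone) | C1C(=O)O[C@@H]2[C@@H]1C[C@@H]3OC(C)(C)O[C@]3(C)CC[C@@H]4O[C@@]4(C)CC/C=C(\C)[C@@H]2O[Si](CC)(CC)CC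
F5 | step 13 | C15 (dimethylamino)methyl derivative of F4 (Mannich base; C15 configuration not defined, lost on elimination) | CN(C)CC1C(=O)O[C@@H]2[C@@H]1C[C@@H]3OC(C)(C)O[C@]3(C)CC[C@@H]4O[C@@]4(C)CC/C=C(\C)[C@@H]2O[Si](CC)(CC)CC
F6 | step 13 | trimethylammonium iodide from F5 | C[N+](C)(C)CC1C(=O)O[C@@H]2[C@@H]1C[C@@H]3OC(C)(C)O[C@]3(C)CC[C@@H]4O[C@@]4(C)CC/C=C(\C)[C@@H]2O[Si](CC)(CC)CC.[I-]
F7 | step 11 | C13 trimethylsilyl ether of F8 | IC[C@@H]1OC(C)(C)O[C@]1(C)CC[C@@H]2O[C@@]2(C)CC/C=C(\C)[C@@H](O[Si](C)(C)C)[C@@H]3OC(=O)C(CS(=O)(=O)c4ccccc4)=C3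
F8 | step 11 | (13R,14R) syn epimer of 16 | IC[C@@H]1OC(C)(C)O[C@]1(C)CC[C@@H]2O[C@@]2(C)CC/C=C(\C)[C@@H](O)[C@@H]3OC(=O)C(CS(=O)(=O)c4ccccc4)=C3
F9 | step 11 | (13S,14R) C13 formate of 16 | IC[C@@H]1OC(C)(C)O[C@]1(C)CC[C@@H]2O[C@@]2(C)CC/C=C(\C)[C@H](OC=O)[C@@H]3OC(=O)C(CS(=O)(=O)c4ccccc4)=C3
F0 | step 14 | none | none
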